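The two forms of the catalyst, Zd and Zf, always add up to their charge, and the first two steps together are Za + Zb ⇌ Zg + Zc, with the catalyst coming out as it went in.

    Zd + Zb ⇌ Zf + Zc (K1 = 1.1, k1 = 0.71 /M/s)
    Za + Zf ⇌ Zg + Zd (K2 = 0.88, k2 = 0.98 /M/s)
    Za + Ze → Zh (k3 = 0.077 /M/s)
    Zj ⇌ Zg, rate k4*(cs4 - [Zg]) while solid is left; crystals form when [Zg] > cs4 (cs4 = 0.073 M, k4 = 0.0097 /s)

Za 0.074 M; Zb 0.0740 M; Ze 1.48 mM; Zd 1.9 mM; time 40 min; volume of the second phase over the first 1.0

- amounts and yields of Zg count Zj too
- in the second phase: Zb, Zc; everything else is in the first
- charges count per volume of the first phase; a concentration in a rate is the amount of a species over the volume of its own phase; every rate counts per litre of the first phase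
- given per volume of solution although it is solid: Zj
- run time (flask): 40 min

- the Zg and Zj together standing at 40 min, as a percentage of the Za charged
- the change that raises the amount of Zg and Zj together at 40 min, in percent of the Za charged most ("none" if none brings more than 2 percentage points) (teal / green / violet / none)
- amount of Zg and Zj together at 40 min, in percent of the Za charged, after green

- teal: doubling the dissolution coefficient of step 4, all else as stated
- green: doubling the solubility in step 4, all else as stated
- violet: doubling the amount of Zb, all else as stated

Taken together, those two steps have the equilibrium constant 0.968. With equal charges, the share of Za turned at equilibrium is the root of that constant over one plus the root, 49.6%. This flask's ceiling for dissolved Zg is therefore 36.7 mM, lower than the solubility of 0.073 M, so no Zj is expected, and teal and green should change nothing.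

The speed is reckoned from the cycle. Its two steps in series have a sum of rate terms of 0.125 /s at the start and 0.128 /s at the ceiling. With that sum steady and the constant near one, the gap to the ceiling shrinks exponentially. Its relaxation time, the sum of the two forward constants over 2 times the catalyst charge and their product, is 10.7 min. This is the crossing from kinetic to thermodynamic control, and the run of 40 min is longer than it, by a factor of 3.74.

Ze meets Za with a life of 2.93 min, shorter than the relaxation time, so the reckoning takes its charge off Za at once. The ceiling becomes 48.6% of the Za charged, and the yield 47.4%.

The weak link is the equal charges: after the share of Ze, Za stands at 72.5 mM, less than the 74 mM of Zb, and Zf holds part of the catalyst. With Zb near Zc, Zf takes 0.995 mM. The share then goes on the mean of free Za and charged Zb, less 0.497 mM, which gives a ceiling of 48.4% and a yield of 47.3%.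

Violet, with the constant taken as one, lifts the ceiling to 65.8%. If the relaxation time still holds, the yield is 64.2%, more than the 47.3% reckoned for the flask as charged.

The forecast says 47.3%, violet and 47.3%, with the words “Crystals never form, so teal and green change nothing.”

The flask gives 47.3%, with violet best, a gain of 16 percentage points, and 47.3% after green. Zj stands at 0% at 40.0 min. The relaxation time, used again at 10.0 min, gives 29.4%, and the flask then holds 29.4% of the Za charged as Zg and Zj.

A neighbour flask charged with 7.6 × 10⁻⁴ M of Zd has a relaxation time of 26.6 min, so its run lasts 1.50 of them. Zf holds less there, which puts that neighbour's ceiling at 48.8%, and the reckoning gives 38.0%. The neighbour flask gives 38.0%.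

The numbers are assumed; the flask was simulated.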